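The readings are calculated for substances that don't exist.

Count the partner.

| flask | substrate | partner | protic impurity | remark | time |
|---|---|---|---|---|---|
| alpha | 0.50 mM | 0.29 mM (in portions, 4) | 0.50 mM | run made earlier; portions every 20 s |  |
| zeta | 0.50 mM | 0.67 mM (in portions, 4) | 0.50 mM | run made earlier; portions every 20 s |  |
| north | 0.50 mM | 0.400 mM (in portions, 4) | 0.500 mM | the portions of partner follow each other after 20 s, the first at the start | 10 min |
| west | 0.50 mM | 0.800 mM | 0.500 mM | everything together at the start | 10 min |

- alpha (time / min: product / %, substrate / %): 0.667: 28.0, 60.9; 2.00: 55.9, 39.8; 3.00: 55.8, 40.0; 5.00: 56.0, 39.3; 8.00: 56.0, 39.6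
- zeta (time / min: product / %, substrate / %): 1.33: 98.5, 1.7; 3.00: 99.7, 0.2; 4.00: 99.4, 0; 6.00: 100.0, 0; 8.00: 100.2, 0.3

(each reading ± 0.3 percentage points)

1. the flask that ends with the higher amount of product, in percent of the substrate charged, or "neither" when 2 percentage points or less lies between them (north / west / neither)
2. final product, as a percentage of the substrate charged, in north
3. final product, as a percentage of the substrate charged, in west

- steps thought possible: partner + intermediate -> product; partner + protic impurity -> quenched reagent; substrate <-> intermediate + leaving ligand

Each partner ends as product or as quenched reagent. So north has a ceiling, its charge over the substrate: 80.0%, with partner the limiting reagent. West's limiting reagent is the substrate, so its ceiling is 100%.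

Alpha levelled off at 56.0%, which leaves 0.0100 mM of its partner lost. That is a small difference of readings, so it carries their scatter of 0.3 percentage points.

Partner stands in both the quench rate and the capture rate, so it cancels from their ratio. Suppose the substrate step stays at equilibrium. Then intermediate goes as substrate over leaving ligand, and leaving ligand follows product. With protic impurity taken as unchanged, loss per product therefore rises with product over remaining substrate.

Summed up to a fractional yield y, this gives the toll: substrate charge times (ln(1/(1−y)) − y). Alpha's toll is 0.130 mM, so alpha lost 0.0766 of partner per unit of toll. Call that the quench factor. North and west carry alpha's protic impurity.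

Toll per product rises with yield, so on this reckoning north loses at least alpha's share, and its ceiling falls to 77.2%. For a floor, charge north the toll of its first ceiling, 0.405 mM. That costs 0.0310 mM and leaves 73.8%.

West's toll up to zeta's 98.5% costs 0.123 mM, less than its excess of 0.300 mM. So I put west above that reading and ahead of north.

The forecast, inside both brackets, says west, with 76% for north and 100% for west, and of north it says “north loses about 0.02 mM of its 0.40 mM”.

The flasks give 75.5% for north and >99.9% for west, so west ends higher.

    partner + intermediate → product (k = 28000 M⁻¹ s⁻¹)
    partner + protic impurity → quenched reagent (k = 66.0 M⁻¹ s⁻¹)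
    substrate ⇌ intermediate + leaving ligand (K = 3.40 × 10⁻⁵ M, k = 0.200 s⁻¹)

North's partner stood at 0% after 1.00 min, just before the last addition, and from 5.00 min product held at 75.5% beside 22.5% substrate. In west, capture did half its turnover by 0.0621 min and quenching by 0.232 min, and after 10.0 min west held 0.300 mM of quenched reagent. At north's yield the quench factor gives 0.0250 mM, and north holds 0.0225 mM. West's neighbour with 1.2 mM substrate ended at 61.3%. There the factor gives 0.0309 mM, and that flask holds twice that, 0.0648 mM.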